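**Retrosynthetic overview**
1. Salimabromide ⇐ didebromo tetracycle, by a late twofold aromatic bromination at the two positions ortho to ethyl.
2. Tetralin ring (last ring, the bond between the two quaternary carbons) ⇐ bridged keto-lactone carrying an o-isopropenylaryl group: a tertiary benzylic cation is captured by the γ-carbon of the cycloheptenone dienol ether.
3. γ-Lactone ⇐ 6-aryl-5-acyl-cyclohept-2-enone: oxygenation α′ to the ketone, then acyl transfer that releases the chiral oxazolidinone.
4. Cycloheptenone ⇐ cyclohexene silyl enol ether by one-carbon ring expansion ⇐ auxiliary-controlled Diels–Alder of a cinnamoyl imide with a 2-silyloxy-1,3-pentadiene (sets the benzylic stereocentre, from which all others follow).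
5. Ring order forward: cyclohexene → cycloheptenone → lactone → tetralin; the arene comes from 4′-ethylacetophenone by ketone-directed C–H alkenylation.

Assumption: the presumed biogenesis is taken to be a polyketide aryl-cycloheptenone carboxylate that is oxygenated next to the ketone and lactonises, then closes the tetralin by attack of its dienol γ-carbon on a tertiary benzylic cation, with enzymatic dibromination of the arene last.

**Route**

Step 1
Reactants: 1 (S)-4-benzyloxazolidin-2-one; 2 acryloyl chloride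
Product: 3 (4S)-3-acryloyl-4-benzyl-1,3-oxazolidin-2-one
Conditions: MeMgBr, THF, 0 °C; then 2, −78 → 0 °C
Reagents that add atoms: none
Why: N-acylation of the bromomagnesium salt of the oxazolidinone with the acid chloride (Evans imide formation) installs the chiral controller without polymerising the acrylate, and no new stereocentre is formed.

Step 2
Reactants: 4 4′-ethylacetophenone; 3 (4S)-3-acryloyl-4-benzyl-1,3-oxazolidin-2-one
Product: 5 (4S)-3-[(2E)-3-(2-acetyl-5-ethylphenyl)prop-2-enoyl]-4-benzyl-1,3-oxazolidin-2-one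
Conditions: [RuCl2(p-cymene)]2 (3 mol%), AgSbF6 (12 mol%), Cu(OAc)2·H2O (2 equiv), ClCH2CH2Cl, 110 °C
Reagents that add atoms: none
Why: Ketone-directed ruthenium-catalysed oxidative C–H alkenylation (Fujiwara–Moritani type) is established for acetophenones with acrylates and acrylamides (the imide partner is an extension of that scope), the two ortho positions of 4 are equivalent, and β-hydride elimination gives the E alkene.

Step 3
Reactants: 5 acetylaryl cinnamoyl imide
Product: 6 (4S)-4-benzyl-3-{(2E)-3-[5-ethyl-2-(prop-1-en-2-yl)phenyl]prop-2-enoyl}-1,3-oxazolidin-2-one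
Conditions: Zn, CH2Br2, TiCl4, THF/CH2Cl2, 0 °C → rt
Reagents that add atoms: dibromomethane BrCBr
Why: Lombardo–Takai methylenation converts the hindered, enolisable aryl methyl ketone into the 1,1-disubstituted alkene and leaves imide carbonyls and the enoyl alkene untouched.

Step 4
Reactants: 7 (E)-pent-3-en-2-one
Product: 8 (E)-2-(tert-butyldimethylsilyloxy)penta-1,3-diene
Conditions: TBSOTf, Et3N, Et2O, 0 °C
Reagents that add atoms: tert-butyldimethylsilyl trifluoromethanesulfonate CC(C)(C)[Si](C)(C)OS(=O)(=O)C(F)(F)F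
Why: Soft enolisation (silyl triflate/amine) at the kinetic α′-methyl group gives the 2-silyloxy diene with the E alkene retained.

Step 5
Reactants: 6 isopropenylaryl cinnamoyl imide; 8 (E)-2-(tert-butyldimethylsilyloxy)penta-1,3-diene
Product: 9 (4S)-4-benzyl-3-{[(1S,2S,6S)-4-(tert-butyldimethylsilyloxy)-6-[5-ethyl-2-(prop-1-en-2-yl)phenyl]-2-methylcyclohex-3-en-1-yl]carbonyl}-1,3-oxazolidin-2-one
Conditions: Et2AlCl (1.4 equiv), CH2Cl2, −78 → −30 °C
Reagents that add atoms: none
Why: Evans auxiliary-controlled Lewis-acid Diels–Alder reaction, in which the aluminium-chelated s-cis imide is attacked on the face opposite the benzyl group (setting the benzylic centre S), the nucleophilic CH2 terminus of the diene bonds to the β-carbon, the E dienophile fixes aryl and acyl trans, and the endo mode places the methyl cis to the acyl group.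

Step 6
Reactants: 9 cyclohexene silyl enol ether
Product: 10 (4S)-4-benzyl-3-{[(1S,2S,3S,4S,6S)-6-(tert-butyldimethylsilyloxy)-4-[5-ethyl-2-(prop-1-en-2-yl)phenyl]-2-methylbicyclo[4.1.0]heptan-3-yl]carbonyl}-1,3-oxazolidin-2-one
Conditions: Et2Zn, CH2I2, CH2Cl2, 0 °C
Reagents that add atoms: diiodomethane ICI
Why: Furukawa–Simmons–Smith cyclopropanation is fastest for the electron-rich silyl enol ether, which should react ahead of the twisted, hindered isopropenyl arene; the carbenoid adds anti to the allylic methyl, and both new centres are erased in step 7.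

Step 7
Reactants: 10 silyloxycyclopropane
Product: 12 (4S)-4-benzyl-3-{[(1S,2S,7S)-7-[5-ethyl-2-(prop-1-en-2-yl)phenyl]-2-methyl-5-oxocyclohept-3-en-1-yl]carbonyl}-1,3-oxazolidin-2-one, via β-chloro cycloheptanone 11 (not isolated)
Conditions: FeCl3 (2.2 equiv), DMF, 0 °C → rt; then DBU, CH2Cl2, 0 °C
Reagents that add atoms: none
Why: Ito–Saegusa ring expansion, in which one-electron oxidation by FeCl3 gives the alkoxy radical, β-scission of the ring-fusion bond gives the β-chloro cycloheptanone, and E1cB loss of HCl gives the conjugated enone with the inserted carbon on the side fixed by the Diels–Alder enol ether.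

Step 8
Reactants: 12 cycloheptenone imide
Product: 14 (1S,2S,6S,9S)-9-[5-ethyl-2-(prop-1-en-2-yl)phenyl]-2-methyl-7-oxabicyclo[4.2.1]non-3-ene-5,8-dione, via α′-hydroxy ketone 13 (not isolated)
Conditions: LiN(SiMe3)2, THF, −78 °C; 2-(phenylsulfonyl)-3-phenyloxaziridine, −78 → 0 °C; aq NH4Cl
Reagents that add atoms: 2-(phenylsulfonyl)-3-phenyloxaziridine O=S(=O)(c1ccccc1)N1OC1c1ccccc1
Why: Kinetic α′-enolisation of the enone (the α-branched imide resists enolisation through allylic strain) and Davis enolate hydroxylation anti to the neighbouring aryl group place the new oxygen cis to the acyl group, so the alkoxide lactonises by acyl transfer from the N-acyl oxazolidinone and expels the auxiliary.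

Step 9
Reactants: 14 bridged keto-lactone
Product: 17 didebromosalimabromide (the tetracycle of the target with H in place of both Br), via tertiary benzylic chloride 15 (not isolated), via silyl dienol ether chloride 16 (not isolated)
Conditions: HCl (g), CH2Cl2, −40 °C, purge; Et3N, TBSOTf, −78 → −20 °C; AgOTf, −78 → 0 °C (one pot)
Reagents that add atoms: none
Why: Proposed new method: Markovnikov hydrochlorination gives the tertiary benzylic chloride, the bridgehead α′ carbon cannot enolise so soft enolisation gives only the extended silyl dienol ether, and silver-assisted ionisation lets its γ-carbon attack the tertiary benzylic cation held over it by the benzylic bridge (six-membered ring, only the face syn to the aryl group is reachable, which fixes the methyl-bearing quaternary centre, and elimination merely returns 14); the closest known reaction types are the Reetz tert-alkylation of silyl enol ethers with SN1-active tertiary halides and γ-selective vinylogous Mukaiyama alkylations.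

Step 10
Reactants: 17 didebromosalimabromide
Product: 18 salimabromide
Conditions: Br2 (2.2 equiv), AgO2CCF3 (2.2 equiv), CF3CO2H, 0 °C → rt
Reagents that add atoms: bromine BrBr
Why: Electrophilic aromatic bromination by trifluoroacetyl hypobromite goes to the two positions ortho to ethyl (each ortho or para to two alkyl groups), the position beside the CMe2 group is sterically blocked, and the enone cannot enolise (bridgehead α′ carbon, quaternary γ carbon) so it is not brominated.

**Compound list**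
1 | (S)-4-benzyloxazolidin-2-one | O=C1N[C@@H](Cc2ccccc2)CO1 | starting material
2 | acryloyl chloride | C=CC(=O)Cl | starting material
3 | (4S)-3-acryloyl-4-benzyl-1,3-oxazolidin-2-one | C=CC(=O)N1C(=O)OC[C@@H]1Cc1ccccc1 | intermediate
4 | 4′-ethylacetophenone | CCc1ccc(cc1)C(C)=O | starting material
5 | (4S)-3-[(2E)-3-(2-acetyl-5-ethylphenyl)prop-2-enoyl]-4-benzyl-1,3-oxazolidin-2-one | CCc1ccc(C(C)=O)c(c1)/C=C/C(=O)N1C(=O)OC[C@@H]1Cc1ccccc1 | intermediate
6 | (4S)-4-benzyl-3-{(2E)-3-[5-ethyl-2-(prop-1-en-2-yl)phenyl]prop-2-enoyl}-1,3-oxazolidin-2-one | CCc1ccc(C(C)=C)c(c1)/C=C/C(=O)N1C(=O)OC[C@@H]1Cc1ccccc1 | intermediate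
7 | (E)-pent-3-en-2-one | C/C=C/C(C)=O | starting material
8 | (E)-2-(tert-butyldimethylsilyloxy)penta-1,3-diene | C/C=C/C(=C)O[Si](C)(C)C(C)(C)C | intermediate
9 | (4S)-4-benzyl-3-{[(1S,2S,6S)-4-(tert-butyldimethylsilyloxy)-6-[5-ethyl-2-(prop-1-en-2-yl)phenyl]-2-methylcyclohex-3-en-1-yl]carbonyl}-1,3-oxazolidin-2-one (aryl trans to acyl, methyl cis to acyl) | CCc1ccc(C(C)=C)c(c1)[C@H]1CC(O[Si](C)(C)C(C)(C)C)=C[C@H](C)[C@@H]1C(=O)N1C(=O)OC[C@@H]1Cc1ccccc1 | intermediate
10 | (4S)-4-benzyl-3-{[(1S,2S,3S,4S,6S)-6-(tert-butyldimethylsilyloxy)-4-[5-ethyl-2-(prop-1-en-2-yl)phenyl]-2-methylbicyclo[4.1.0]heptan-3-yl]carbonyl}-1,3-oxazolidin-2-one (cyclopropane anti to the methyl) | CCc1ccc(C(C)=C)c(c1)[C@H]1C[C@@]2(O[Si](C)(C)C(C)(C)C)C[C@H]2[C@H](C)[C@@H]1C(=O)N1C(=O)OC[C@@H]1Cc1ccccc1 | intermediate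
11 | (4S)-4-benzyl-3-{[(1R,2R,7S)-3-chloro-7-[5-ethyl-2-(prop-1-en-2-yl)phenyl]-2-methyl-5-oxocycloheptyl]carbonyl}-1,3-oxazolidin-2-one (C3 epimers, other centres as in 10) | CCc1ccc(C(C)=C)c(c1)[C@H]1CC(=O)CC(Cl)[C@H](C)[C@@H]1C(=O)N1C(=O)OC[C@@H]1Cc1ccccc1 | intermediate
12 | (4S)-4-benzyl-3-{[(1S,2S,7S)-7-[5-ethyl-2-(prop-1-en-2-yl)phenyl]-2-methyl-5-oxocyclohept-3-en-1-yl]carbonyl}-1,3-oxazolidin-2-one | CCc1ccc(C(C)=C)c(c1)[C@H]1CC(=O)C=C[C@H](C)[C@@H]1C(=O)N1C(=O)OC[C@@H]1Cc1ccccc1 | intermediate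
13 | (4S)-4-benzyl-3-{[(1S,2S,6S,7S)-7-[5-ethyl-2-(prop-1-en-2-yl)phenyl]-6-hydroxy-2-methyl-5-oxocyclohept-3-en-1-yl]carbonyl}-1,3-oxazolidin-2-one (formed as its lithium alkoxide) | CCc1ccc(C(C)=C)c(c1)[C@H]1[C@H](O)C(=O)C=C[C@H](C)[C@@H]1C(=O)N1C(=O)OC[C@@H]1Cc1ccccc1 | intermediate
14 | (1S,2S,6S,9S)-9-[5-ethyl-2-(prop-1-en-2-yl)phenyl]-2-methyl-7-oxabicyclo[4.2.1]non-3-ene-5,8-dione | CCc1ccc(C(C)=C)c(c1)[C@H]1[C@@H]2OC(=O)[C@H]1[C@@H](C)C=CC2=O | intermediate
15 | (1S,2S,6S,9S)-9-[2-(2-chloropropan-2-yl)-5-ethylphenyl]-2-methyl-7-oxabicyclo[4.2.1]non-3-ene-5,8-dione | CCc1ccc(C(C)(C)Cl)c(c1)[C@H]1[C@@H]2OC(=O)[C@H]1[C@@H](C)C=CC2=O | intermediate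
16 | (1R,6S,9S)-5-(tert-butyldimethylsilyloxy)-9-[2-(2-chloropropan-2-yl)-5-ethylphenyl]-2-methyl-7-oxabicyclo[4.2.1]nona-2,4-dien-8-one | CCc1ccc(C(C)(C)Cl)c(c1)[C@H]1[C@@H]2OC(=O)[C@H]1C(C)=CC=C2O[Si](C)(C)C(C)(C)C | intermediate
17 | didebromosalimabromide: the tetracycle of 18 with H in place of both Br (benzylic CH S; O–CH S; lactone α-CH R; methyl-bearing quaternary C R) | CCc1ccc2c(c1)[C@H]1[C@@H]3OC(=O)[C@H]1[C@@](C)(C=CC3=O)C2(C)C | intermediate
18 | salimabromide (benzylic CH S; O–CH S; lactone α-CH R; methyl-bearing quaternary C R) | CCc1c(Br)cc2c(c1Br)[C@H]1[C@@H]3OC(=O)[C@H]1[C@@](C)(C=CC3=O)C2(C)C | target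

**Count and risk**
Total steps: 10. Longest linear sequence: 9 (steps 1, 2, 3, 5, 6, 7, 8, 9, 10). Steps most likely to fail: 9, 5 and 6.

Step 9 (closure between two fully substituted carbons). If ionisation only returns the alkene, the closure is changed from polar to radical. The fallback sets out from 14: TBSOTf/Et3N gives the silyl dienol ether (1R,6S,9S)-5-(tert-butyldimethylsilyloxy)-9-[5-ethyl-2-(prop-1-en-2-yl)phenyl]-2-methyl-7-oxabicyclo[4.2.1]nona-2,4-dien-8-one F1. Hydrogen-atom transfer from an iron hydride (Fe(acac)3, PhSiH2(Oi-Pr), THF, rt) to the isopropenyl group gives the tertiary benzylic radical, which adds 6-exo to the diene terminus. Oxidation of the resulting silyloxyallyl radical by trivalent iron and loss of the silyl group on work-up give the enone, and the fallback comes back to the route at 17.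

Step 5 (hindered β-aryl dienophile with an acid-sensitive diene). If the cycloaddition is slow or the silyl enol ether is lost, the ring is built by two separate Michael additions. The fallback sets out from 6 (with 8): a TiCl4-promoted Mukaiyama–Michael addition on the chelated imide, followed by aqueous work-up, gives the open-chain keto imide (4S)-4-benzyl-3-{(3S,6E)-3-[5-ethyl-2-(prop-1-en-2-yl)phenyl]-5-oxooct-6-enoyl}-1,3-oxazolidin-2-one F2. Soft enolisation of the imide (TiCl4, i-Pr2NEt) closes the six-membered ring by intramolecular Michael addition to the enone, and TBSOTf traps the regiodefined ketone enolate, so the fallback comes back at 9.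

Step 6 (silyl enol ether versus isopropenyl group toward the zinc carbenoid). If both alkenes react, the methylenation is postponed so that only one alkene is present. The fallback sets out from 5: Diels–Alder reaction with 8 under the conditions of step 5 gives the cycloadduct (4S)-3-{[(1S,2S,6S)-6-(2-acetyl-5-ethylphenyl)-4-(tert-butyldimethylsilyloxy)-2-methylcyclohex-3-en-1-yl]carbonyl}-4-benzyl-1,3-oxazolidin-2-one F3. Cyclopropanation (Et2Zn, CH2I2) gives the silyloxycyclopropane (4S)-3-{[(1S,2S,3S,4S,6S)-4-(2-acetyl-5-ethylphenyl)-6-(tert-butyldimethylsilyloxy)-2-methylbicyclo[4.1.0]heptan-3-yl]carbonyl}-4-benzyl-1,3-oxazolidin-2-one F4. Wittig methylenation of the aryl ketone (Ph3P=CH2 from Ph3PCH3Br and KOt-Bu, THF) then comes back to the route at 10.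

**Further compounds**
F1 | step 9 | (1R,6S,9S)-5-(tert-butyldimethylsilyloxy)-9-[5-ethyl-2-(prop-1-en-2-yl)phenyl]-2-methyl-7-oxabicyclo[4.2.1]nona-2,4-dien-8-one | CCc1ccc(C(C)=C)c(c1)[C@H]1[C@@H]2OC(=O)[C@H]1C(C)=CC=C2O[Si](C)(C)C(C)(C)C
F2 | step 5 | (4S)-4-benzyl-3-{(3S,6E)-3-[5-ethyl-2-(prop-1-en-2-yl)phenyl]-5-oxooct-6-enoyl}-1,3-oxazolidin-2-one | CCc1ccc(C(C)=C)c(c1)[C@@H](CC(=O)/C=C/C)CC(=O)N1C(=O)OC[C@@H]1Cc1ccccc1
F3 | step 6 | (4S)-3-{[(1S,2S,6S)-6-(2-acetyl-5-ethylphenyl)-4-(tert-butyldimethylsilyloxy)-2-methylcyclohex-3-en-1-yl]carbonyl}-4-benzyl-1,3-oxazolidin-2-one | CCc1ccc(C(C)=O)c(c1)[C@H]1CC(O[Si](C)(C)C(C)(C)C)=C[C@H](C)[C@@H]1C(=O)N1C(=O)OC[C@@H]1Cc1ccccc1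
F4 | step 6 | (4S)-3-{[(1S,2S,3S,4S,6S)-4-(2-acetyl-5-ethylphenyl)-6-(tert-butyldimethylsilyloxy)-2-methylbicyclo[4.1.0]heptan-3-yl]carbonyl}-4-benzyl-1,3-oxazolidin-2-one | CCc1ccc(C(C)=O)c(c1)[C@H]1C[C@@]2(O[Si](C)(C)C(C)(C)C)C[C@H]2[C@H](C)[C@@H]1C(=O)N1C(=O)OC[C@@H]1Cc1ccccc1
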